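The numbers in the tables are simulated with made-up constants, noise included.

Left-handed product is what the peaks have to give here, and the runs so far stand as follows.

| flask | left-handed substrate | right-handed substrate | gas | racemization catalyst | remark | time |
|---|---|---|---|---|---|---|
| theta | 2.1 M | 2.1 M | 77 mM (held) | 15 mM | run made earlier |  |
| flask | 1.5 M | 1.5 M | 77 mM (held) | 15 mM |  | 15 h |

theta run (percent of the left-handed substrate and right-handed substrate together charged)

| time / h | left-handed product / % |
|---|---|
| 1.33 | 0.3 |
| 2.50 | 0.7 |
| 4.00 | 0.8 |
| 5.00 | 1.5 |
| 6.00 | 1.8 |
| 8.00 | 2.2 |
| 10.0 | 3.2 |

(readings scatter by 0.3 percentage points)

- reagent is single-handed; left-handed substrate and right-handed substrate are mirror images of each other, charged as a racemate, each of them at the stated concentration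
- the earlier runs were read with a standard deviation of 0.3 percentage points
- at the start none of the gas is in solution
- the handed part of reagent does not stay in what it makes, so the products of the two hands are mirror images too

1. left-handed product at 15 h, in percent of the left-handed substrate and right-handed substrate together charged
2. the change that raises the amount of left-handed product at 15 h, in percent of the left-handed substrate and right-handed substrate together charged most ("none" if none brings more than 2 percentage points) (alder / elm / maple / none)
3. amount of left-handed product at 15 h, in percent of the left-handed substrate and right-handed substrate together charged, after alder

- alder: doubling the saturation concentration of gas, all else as stated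
- elm: doubling the amount of racemization catalyst, all else as stated
- maple: doubling the transfer coefficient of the gas, all else as stated

In the theta run left-handed product climbs nearly along a straight line, so its last three readings can be pooled:

g = sum of those readings / sum of their times = 0.00300 h⁻¹

This yield slope, the fraction of all substrate charged that becomes left-handed product per hour, is the bench rule. A pseudo-first-order flask, with steady [reagent] and little substrate used, keeps it at any charge:

y = g × t = 4.50 %

The rule stops if the flask runs on the uptake of gas and its molar rate does not follow the substrate charge. The molar rate then carries over, and the yield slope rises by the ratio of the charges: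

f = 1.40, so y = 6.30 %

The theta run has a single charge, so this reckoning commits to the band between these limits. Both limits scale with the saturation concentration, so alder gives 9.00 % to 12.6 %, a gain of 4.50 % at the lower limit, more than the margin of 2 percentage points. Maple counts toward the upper limit, while elm acts on the balance of the hands, and the lower limit spends 9.00 % of the charged left-handed substrate. The choice here is alder.

The forecast, which chose to “take first order as central”, gives 4.5 %, alder and 8.7 %.

The flask gives 5.41 %, above the lower limit and below the upper. Alder adds 5.2 points, reaching 10.6 %, against 3.4 points from maple and 0.011 points from elm.

    reagent + left-handed substrate → left-handed product (k = 1.30 × 10⁻⁴ M⁻¹ s⁻¹)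
    reagent + right-handed substrate → right-handed product (k = 6.80 × 10⁻⁵ M⁻¹ s⁻¹)
    left-handed substrate + racemization catalyst ⇌ right-handed substrate + racemization catalyst, rate k3*[racemization catalyst]*[left-handed substrate] forward; the back reaction follows from the equilibrium constant (k = 0.00150 M⁻¹ s⁻¹)
    gas ⇌ reagent, rate k4*(csat - [reagent]) (kL = 8.10 × 10⁻⁵ s⁻¹)

The neighbouring flask, the same charge left until 2.5 d, takes the same reckoning: g × t gives 18.0 %, and f lifts that to 25.2 %. It gives 21.6 %, inside that band, with 66 % of the charged left-handed substrate still there.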